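Cuts (hydrindenone numbering: C4=O, C5=C6, C7H2, ring fusion C7a/C3a): after the two silyl groups are removed, the enone ring is opened at C4–C5 and C6–C7 and C4 is rejoined to C7. This gives a fused cyclobutanone and one internal alkyne carrying both side chains. The alkyne is then cut at its allylic CH2–C(sp) bond and the arene at its aryl–prenyl bond.
Enabling feature: in the six-membered ring, C4(=O), the two cis methyl-bearing ring-fusion carbons C3a and C7a, and C7H2 are the four ring atoms of the ketene adduct of 1,2-dimethylcyclopentene. The tetrasubstituted C5=C6 is a masked alkyne.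
Forward order: cyclopentane and arene are bought, and a keteniminium [2+2] fuses the four-membered ring onto the cyclopentene. The chain is joined aryl + prenyl, then allyl + alkynyl, and the six-membered ring comes last by Ni(0)-catalysed two-carbon ring expansion.
Stereochemistry: both quaternary centres are set at once in the [2+2] (cis by suprafacial addition, absolute sense from a C2-symmetric pyrrolidine auxiliary) and are not touched again. The E-alkene comes from E-selective allylic oxidation of the prenyl group.

Key step: step 9

Auxiliary: the enantiomer that leads to the (1R,5R)-cyclobutanone is meant in steps 1 and 2; both enantiomers of the amine are equally available.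

Step 1
Reactants: 1 trans-2,5-dimethylpyrrolidine as a single enantiomer, chosen for the (1R,5R)-ketone 7; 2 acetyl chloride
Product: 3 1-(trans-2,5-dimethylpyrrolidin-1-yl)ethan-1-one
Conditions: Et3N, CH2Cl2, 0 °C → rt
Reagents that add atoms: none
Why: Schotten–Baumann-type N-acylation of a secondary amine by an acid chloride, in which the two stereocentres of the amine take no part.

Step 2
Reactants: 3 1-(trans-2,5-dimethylpyrrolidin-1-yl)ethan-1-one; 4 1,2-dimethylcyclopentene
Product: 7 (1R,5R)-1,5-dimethylbicyclo[3.2.0]heptan-6-one, via keteniminium triflate 5 (not isolated), via cyclobutaniminium triflate 6 (not isolated)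
Conditions: Tf2O (1.1 equiv), 2,6-di-tert-butyl-4-methylpyridine (1.2 equiv), 4 (2 equiv), ClCH2CH2Cl, −15 °C → reflux; then H2O, reflux
Reagents that add atoms: water, O
Why: Keteniminium–alkene [2+2] cycloaddition, in which O-triflation of 3 and loss of triflic acid give the small, strongly electrophilic keteniminium 5; this adds suprafacially to the electron-rich symmetric alkene and sets both quaternary carbons at once with cis methyl groups (the only fusion a bicyclo[3.2.0] frame allows), the C2-symmetric auxiliary, whose two iminium faces are equivalent, decides which of the two enantiotopic faces of either alkene carbon bonds to the iminium carbon and hence the absolute configuration, and water then hydrolyses 6 to the ketone.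

Step 3
Reactants: 8 4-methoxy-2-methylphenol; 9 prenyl bromide (1-bromo-3-methylbut-2-ene)
Product: 11 4-methoxy-2-methyl-6-(3-methylbut-2-en-1-yl)phenol, via sodium phenoxide 10 (not isolated)
Conditions: NaH (1.05 equiv), toluene, 0 °C → rt; then 9 (1.0 equiv), rt
Reagents that add atoms: none
Why: ortho-C-allylation of a phenoxide contact ion pair, in which the sodium-bound oxygen is shielded in toluene so the ring carbon attacks the allylic bromide, and since C4 carries OMe and C2 carries CH3 only alkylation at C6 can re-aromatise.

Step 4
Reactants: 11 4-methoxy-2-methyl-6-(3-methylbut-2-en-1-yl)phenol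
Product: 12 tert-butyl[4-methoxy-2-methyl-6-(3-methylbut-2-en-1-yl)phenoxy]dimethylsilane
Conditions: TBSCl, imidazole, DMF, rt → 40 °C
Reagents that add atoms: tert-butyldimethylsilyl chloride, CC(C)(C)[Si](C)(C)Cl
Why: Imidazole-promoted O-silylation masks the acidic, easily oxidised phenol for the oxidation, organometallic and nickel steps, and the two ortho substituents make this aryl silyl ether robust.

Step 5
Reactants: 12 tert-butyl[4-methoxy-2-methyl-6-(3-methylbut-2-en-1-yl)phenoxy]dimethylsilane
Product: 14 (2E)-4-{2-[(tert-butyldimethylsilyl)oxy]-5-methoxy-3-methylphenyl}-2-methylbut-2-en-1-ol, via enal 13 (not isolated)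
Conditions: SeO2 (0.3 equiv), t-BuOOH (decane, 3 equiv), CH2Cl2, 0 °C → rt; then NaBH4, MeOH, 0 °C on the crude mixture
Reagents that add atoms: selenium dioxide, O=[Se]=O; tert-butyl hydroperoxide, CC(C)(C)OO
Why: Riley allylic oxidation in its catalytic form, in which the ene reaction at the gem-dimethyl end and the [2,3]-shift of the allylseleninic acid place oxygen on the methyl group trans to the chain and so give the E-alcohol, and the borohydride returns the over-oxidised share (13) to 14 by 1,2-reduction.

Step 6
Reactants: 14 (2E)-4-{2-[(tert-butyldimethylsilyl)oxy]-5-methoxy-3-methylphenyl}-2-methylbut-2-en-1-ol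
Product: 15 {2-[(2E)-4-bromo-3-methylbut-2-en-1-yl]-4-methoxy-6-methylphenoxy}(tert-butyl)dimethylsilane
Conditions: CBr4, PPh3, CH2Cl2, −20 → 0 °C
Reagents that add atoms: carbon tetrabromide, BrC(Br)(Br)Br
Why: Appel reaction, in which bromide displaces the alkoxyphosphonium group at the primary allylic carbon under neutral conditions, so neither allylic transposition nor loss of the E geometry or of the silyl ether is expected.

Step 7
Reactants: 16 2-methylpent-4-yn-2-ol
Product: 17 triethyl[(2-methylpent-4-yn-2-yl)oxy]silane
Conditions: TESOTf, 2,6-lutidine, CH2Cl2, 0 °C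
Reagents that add atoms: triethylsilyl trifluoromethanesulfonate, CC[Si](CC)(CC)OS(=O)(=O)C(F)(F)F
Why: Silyl triflate silylation is the standard way to cap a tertiary alcohol, and the TES ether removes the proton that would quench the organometallic species of steps 8 and 9 and enlarges this arm for the orientation control of step 9.

Step 8
Reactants: 17 triethyl[(2-methylpent-4-yn-2-yl)oxy]silane; 15 {2-[(2E)-4-bromo-3-methylbut-2-en-1-yl]-4-methoxy-6-methylphenoxy}(tert-butyl)dimethylsilane
Product: 19 tert-butyl(2-{(2E)-3,8-dimethyl-8-[(triethylsilyl)oxy]non-2-en-5-yn-1-yl}-4-methoxy-6-methylphenoxy)dimethylsilane, via alkynylmagnesium bromide 18 (not isolated)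
Conditions: EtMgBr (1.05 equiv), THF, 0 → 40 °C; CuBr·SMe2 (10 mol %), then 15, 0 → 50 °C
Reagents that add atoms: none
Why: Copper-catalysed coupling of an alkynyl Grignard reagent with a primary allylic bromide, in which attack at the open CH2Br carbon (SN2) rather than at the internal CH (SN2′) keeps the E-alkene in place, and the carbonate-free medium spares the aryl silyl ether and does not isomerise the skipped enyne.

Step 9
Reactants: 7 (1R,5R)-1,5-dimethylbicyclo[3.2.0]heptan-6-one; 19 tert-butyl(2-{(2E)-3,8-dimethyl-8-[(triethylsilyl)oxy]non-2-en-5-yn-1-yl}-4-methoxy-6-methylphenoxy)dimethylsilane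
Product: 20 (3aR,7aR)-6-[(2E)-4-{2-[(tert-butyldimethylsilyl)oxy]-5-methoxy-3-methylphenyl}-2-methylbut-2-en-1-yl]-3a,7a-dimethyl-5-{2-methyl-2-[(triethylsilyl)oxy]propyl}-1,2,3,3a,7,7a-hexahydro-4H-inden-4-one
Conditions: Ni(cod)2 (15 mol %), IPr free carbene (15 mol %), 7 (2 equiv), toluene, 100 °C, slow addition of 19
Reagents that add atoms: none
Why: Ni(0) couples the strained carbonyl group of 7 and the alkyne of 19 by oxidative cyclisation to a spiro oxanickelacyclopentene, β-carbon elimination driven by release of four-ring strain hands the cyclobutane CH2 to nickel to give a seven-membered nickelacycle, and C(sp3)–C(sp2) reductive elimination forms the enone and frees Ni(0). The closest known reaction type is this same Ni(0)-catalysed intermolecular insertion of internal dialkyl alkynes into the C(O)–Cα bond of cyclobutanones to give 2,3-disubstituted cyclohex-2-enones, applied here to a more crowded ketone and an unsymmetrical alkyne. The only ring made, the cyclohexenone, arises by two-carbon expansion of the four-membered ring (formal [4+2] of the C(O)–C–C–CH2 unit with the alkyne; new bonds C4–C5 and C6–C7, old C(O)–CH2 bond broken) and not by closing an open chain. No stereocentre is created, and because the bond that breaks ends at the carbonyl carbon and at a CH2 group, both quaternary centres pass unchanged into 20 as (3aR,7aR), while the E-alkene is a spectator. Site selectivity (cleavage of C(O)–CH2 and not of C(O)–C(quaternary)) should follow from the easier migration of the unhindered primary carbon to nickel, and the neopentyl-type Ni–CH2 so formed has no β-hydrogen, which leaves reductive elimination as its only outlet. Orientation (carbonyl carbon to the alkyne carbon bearing CH2C(CH3)2OSiEt3) is the demanding point and is built into catalyst and substrate: the very large monodentate carbene keeps the neopentyl-like silyloxy arm off the nickel-bound carbon, as in the ligand-size-controlled reversal of regiochemistry known for Ni-catalysed alkyne–carbonyl couplings, and only the isomer with nickel on the allyl-bearing carbon can be stabilised by chelation of the skipped alkene.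

Step 10
Reactants: 20 bis-silylated hydrindenone (as named in step 9)
Product: 21 (3aR,7aR)-6-[(2E)-4-(2-hydroxy-5-methoxy-3-methylphenyl)-2-methylbut-2-en-1-yl]-5-(2-hydroxy-2-methylpropyl)-3a,7a-dimethyl-1,2,3,3a,7,7a-hexahydro-4H-inden-4-one (target)
Conditions: TBAF (4 equiv), AcOH (4 equiv), THF, 0 °C → rt
Reagents that add atoms: none
Why: Fluoride-induced desilylation removes the aryl TBS ether at once and the tertiary TES ether on standing, and the acetic acid buffer keeps the medium from deprotonating the doubly allylic CH2 next to C6, so the skipped diene does not move into conjugation and no stereocentre is at risk.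

Compound list
1 | trans-2,5-dimethylpyrrolidine (single enantiomer; the auxiliary is written without stereodescriptors in the SMILES of 1, 3, 5 and 6) | CC1CCC(C)N1 | starting material
2 | acetyl chloride | CC(=O)Cl | starting material
3 | 1-(trans-2,5-dimethylpyrrolidin-1-yl)ethan-1-one | CC(=O)N1C(C)CCC1C | intermediate
4 | 1,2-dimethylcyclopentene | CC1=C(C)CCC1 | starting material
5 | trans-1-ethenylidene-2,5-dimethylpyrrolidinium triflate (keteniminium salt, not isolated) | C=C=[N+]1C(C)CCC1C.[O-]S(=O)(=O)C(F)(F)F | intermediate
6 | 1-[(1R,5R)-1,5-dimethylbicyclo[3.2.0]heptan-6-ylidene]-trans-2,5-dimethylpyrrolidinium triflate (not isolated) | CC1CCC(C)[N+]1=C1[C@]2(C)CCC[C@]2(C)C1.[O-]S(=O)(=O)C(F)(F)F | intermediate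
7 | (1R,5R)-1,5-dimethylbicyclo[3.2.0]heptan-6-one (cis-fused) | O=C1[C@]2(C)CCC[C@]2(C)C1 | intermediate
8 | 4-methoxy-2-methylphenol | COc1ccc(O)c(C)c1 | starting material
9 | prenyl bromide | CC(C)=CCBr | starting material
10 | sodium 4-methoxy-2-methylphenoxide (not isolated) | COc1ccc([O-])c(C)c1.[Na+] | intermediate
11 | 4-methoxy-2-methyl-6-(3-methylbut-2-en-1-yl)phenol | COc1cc(C)c(O)c(CC=C(C)C)c1 | intermediate
12 | tert-butyl[4-methoxy-2-methyl-6-(3-methylbut-2-en-1-yl)phenoxy]dimethylsilane | COc1cc(C)c(O[Si](C)(C)C(C)(C)C)c(CC=C(C)C)c1 | intermediate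
13 | (2E)-4-{2-[(tert-butyldimethylsilyl)oxy]-5-methoxy-3-methylphenyl}-2-methylbut-2-enal (not isolated) | COc1cc(C)c(O[Si](C)(C)C(C)(C)C)c(C/C=C(\C)C=O)c1 | intermediate
14 | (2E)-4-{2-[(tert-butyldimethylsilyl)oxy]-5-methoxy-3-methylphenyl}-2-methylbut-2-en-1-ol | COc1cc(C)c(O[Si](C)(C)C(C)(C)C)c(C/C=C(\C)CO)c1 | intermediate
15 | {2-[(2E)-4-bromo-3-methylbut-2-en-1-yl]-4-methoxy-6-methylphenoxy}(tert-butyl)dimethylsilane | COc1cc(C)c(O[Si](C)(C)C(C)(C)C)c(C/C=C(\C)CBr)c1 | intermediate
16 | 2-methylpent-4-yn-2-ol | C#CCC(C)(C)O | starting material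
17 | triethyl[(2-methylpent-4-yn-2-yl)oxy]silane | C#CCC(C)(C)O[Si](CC)(CC)CC | intermediate
18 | {4-methyl-4-[(triethylsilyl)oxy]pent-1-yn-1-yl}magnesium bromide (not isolated) | Br[Mg]C#CCC(C)(C)O[Si](CC)(CC)CC | intermediate
19 | tert-butyl(2-{(2E)-3,8-dimethyl-8-[(triethylsilyl)oxy]non-2-en-5-yn-1-yl}-4-methoxy-6-methylphenoxy)dimethylsilane | COc1cc(C)c(O[Si](C)(C)C(C)(C)C)c(C/C=C(\C)CC#CCC(C)(C)O[Si](CC)(CC)CC)c1 | intermediate
20 | (3aR,7aR)-6-[(2E)-4-{2-[(tert-butyldimethylsilyl)oxy]-5-methoxy-3-methylphenyl}-2-methylbut-2-en-1-yl]-3a,7a-dimethyl-5-{2-methyl-2-[(triethylsilyl)oxy]propyl}-1,2,3,3a,7,7a-hexahydro-4H-inden-4-one | COc1cc(C)c(O[Si](C)(C)C(C)(C)C)c(C/C=C(\C)CC2=C(CC(C)(C)O[Si](CC)(CC)CC)C(=O)[C@]3(C)CCC[C@]3(C)C2)c1 | intermediate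
21 | (3aR,7aR)-6-[(2E)-4-(2-hydroxy-5-methoxy-3-methylphenyl)-2-methylbut-2-en-1-yl]-5-(2-hydroxy-2-methylpropyl)-3a,7a-dimethyl-1,2,3,3a,7,7a-hexahydro-4H-inden-4-one | COc1cc(C)c(O)c(C/C=C(\C)CC2=C(CC(C)(C)O)C(=O)[C@]3(C)CCC[C@]3(C)C2)c1 | target

Total step count: 10.
Longest linear sequence: 7 steps (8 → 11 → 12 → 14 → 15 → 19 → 20 → 21; steps 3, 4, 5, 6, 8, 9, 10).

Steps most likely to fail

1. Step 9.
- Both alkyne carbons carry a CH2 group and differ only further out, so the alkyne may enter the oxidative cyclisation in the reverse orientation.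
- The crowded carbonyl group may also react more slowly than the valuable enyne oligomerises on nickel.
- The fallback sets out from 18 and 7 and comes back at 20. It fixes the orientation with a metalloid placeholder and attaches the aryl chain only after the ring expansion.
- The Grignard reagent 18 is quenched with Bu3SnCl to give the alkynylstannane tributyl{4-methyl-4-[(triethylsilyl)oxy]pent-1-yn-1-yl}stannane F1.
- F1 is cheap and can be used in excess over 7 in the same type of Ni(0)-catalysed insertion, which also helps a sluggish ketone.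
- As with silyl- and stannyl-substituted alkynes in Ni(0) oxidative cyclisations generally, the carbon bearing the large metalloid group takes the nickel-bound position. The carbonyl carbon therefore bonds to the carbon with the silyloxy arm, and tin ends at C6 in the β-stannyl enone F2.
- A Stille coupling of F2 with the allylic bromide 15 (Pd2(dba)3, AsPh3, CuI, DMF) at its primary carbon then gives 20.

2. Step 2.
- The auxiliary may discriminate poorly between the two enantiotopic faces of either alkene carbon, which would lower the enantiomeric purity.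
- The developing tertiary cation may lose a proton (ene-type acylation) instead of closing the four-membered ring.
- The fallback sets out from 4 and comes back at 7. It separates ring formation from stereocontrol.
- Dichloroketene (Cl3CCOCl, Zn–Cu, Et2O) should add to 4 to give the racemic dichlorocyclobutanone F3, and Zn/AcOH should remove both chlorine atoms to give the racemic ketone F4.
- Acetalisation with (R,R)-hydrobenzoin (TsOH, benzene, Dean–Stark) creates no new stereocentre because the diol is C2-symmetric. It gives only the (1R,5R)-spiroacetal F5 and the (1S,5S)-spiroacetal F6, which are separated by chromatography or crystallisation.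
- Aqueous acid then hydrolyses F5 to 7.
- The same acetal sequence can also raise the enantiomeric purity of material from step 2.

3. Step 3.
- O-alkylation may compete, as may attack at the methyl-bearing ortho carbon and acid-induced ring closure of the product to a chroman.
- The fallback sets out from 8 and comes back at 14. It replaces phenoxide alkylation by an aryl-metal route that also bypasses steps 4 and 5.
- Bromination ortho to the hydroxyl group (NBS, MeCN, 0 °C) gives the bromophenol F7, and TBSCl/imidazole gives its silyl ether F8.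
- Magnesium insertion in THF gives the arylmagnesium bromide F9.
- CuI-catalysed SN2′ opening of 2-methyl-2-vinyloxirane by F9 (THF, −30 °C) should deliver the E-allylic alcohol 14 as the main isomer.

Further compounds
F1 | step 9 | tributyl{4-methyl-4-[(triethylsilyl)oxy]pent-1-yn-1-yl}stannane | CCCC[Sn](CCCC)(CCCC)C#CCC(C)(C)O[Si](CC)(CC)CC
F2 | step 9 | (3aR,7aR)-3a,7a-dimethyl-5-{2-methyl-2-[(triethylsilyl)oxy]propyl}-6-(tributylstannyl)-1,2,3,3a,7,7a-hexahydro-4H-inden-4-one | CCCC[Sn](CCCC)(CCCC)C1=C(CC(C)(C)O[Si](CC)(CC)CC)C(=O)[C@]2(C)CCC[C@]2(C)C1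
F3 | step 2 | cis-7,7-dichloro-1,5-dimethylbicyclo[3.2.0]heptan-6-one (racemate, both enantiomers written) | O=C1[C@]2(C)CCC[C@]2(C)C1(Cl)Cl.O=C1[C@@]2(C)CCC[C@@]2(C)C1(Cl)Cl
F4 | step 2 | cis-1,5-dimethylbicyclo[3.2.0]heptan-6-one (racemate, both enantiomers written) | O=C1[C@]2(C)CCC[C@]2(C)C1.O=C1[C@@]2(C)CCC[C@@]2(C)C1
F5 | step 2 | (R,R)-hydrobenzoin acetal of (1R,5R)-1,5-dimethylbicyclo[3.2.0]heptan-6-one | O1[C@H](c2ccccc2)[C@@H](c2ccccc2)OC13[C@]2(C)CCC[C@]2(C)C3
F6 | step 2 | (R,R)-hydrobenzoin acetal of (1S,5S)-1,5-dimethylbicyclo[3.2.0]heptan-6-one (removed) | O1[C@H](c2ccccc2)[C@@H](c2ccccc2)OC13[C@@]2(C)CCC[C@@]2(C)C3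
F7 | step 3 | 2-bromo-4-methoxy-6-methylphenol | COc1cc(C)c(O)c(Br)c1
F8 | step 3 | (2-bromo-4-methoxy-6-methylphenoxy)(tert-butyl)dimethylsilane | COc1cc(C)c(O[Si](C)(C)C(C)(C)C)c(Br)c1
F9 | step 3 | {2-[(tert-butyldimethylsilyl)oxy]-5-methoxy-3-methylphenyl}magnesium bromide | COc1cc(C)c(O[Si](C)(C)C(C)(C)C)c([Mg]Br)c1
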